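**Retrosynthetic overview**

1. Feature: the benzene ring of the chromene carries five contiguous oxygens (C5–OH, C6/C7/C8–OMe, ring O1 on C8a) and a single carbon substituent (C4 on C4a). It is therefore disconnected into dimethyl squarate (C5–C8 with their oxygens) and the enol-ether C=C of a 2,2-disubstituted 3,4-dihydro-2H-pyran (C4a, C8a, O1), joined as a 4-(dihydropyran-6-yl)-2,3,4-trimethoxycyclobutenone whose thermal 4π-opening/6π-closure forms C4a–C5 and the arene.
2. The C3=C4 double bond is introduced last, by DDQ dehydrogenation of the chroman through the ortho-quinone methide of the C5 phenol.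
3. Dihydropyran: lactol dehydration ← hydroformylation of a tertiary homoallylic alcohol ← catalytic asymmetric allylboration of a methyl ketone (sets C2).
4. Side-chain ring: chiral-imine Michael addition of 2,6-dimethylcyclohexanone to methyl vinyl ketone (quaternary centre), closure to the trans-4a,8-dimethyloctalone (secondary methyl by equilibration), then epoxidation and Eschenmoser–Tanabe fragmentation re-open the auxiliary ring; the methylene is installed after the allylation.
5. Ring order: cyclohexane (from 1) → temporary enone ring (made, then cleaved) → dihydropyran → cyclobutenone (from squarate) → benzene ring (key step).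

Key step: step 12

**Remarks on the chemistry**

- In step 7 the enantiomer of 3,3′-dibromo-BINOL is chosen so as to direct allyl to the Re face of the methyl ketone.
- Compounds 1, 3, 6, 8, 16 and 22 are carried as the stereoisomer mixtures indicated, because the centres concerned are equilibrated (step 3) or destroyed (steps 5, 10, 12) later.
- The quaternary centre from step 2 is expected in high but not complete enantiomeric purity; any minor enantiomer becomes a diastereomer after step 7 and is to be removed by chromatography or crystallisation at 13 or 25.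

**Route**

Step 1
Reactants: 1 2,6-dimethylcyclohexan-1-one (commercial cis/trans mixture); 2 (S)-1-phenylethylamine
Product: 3 (1S)-N-(2,6-dimethylcyclohexylidene)-1-phenylethanamine (ring epimers)
Conditions: TsOH (cat.), toluene, reflux, Dean–Stark
Reagents that add atoms: none
Why: Acid-catalysed ketimine condensation driven by azeotropic removal of water; the ring α-centres epimerise freely through the secondary enamine, so the isomer mixture of 1 is of no consequence.

Step 2
Reactants: 3 (1S)-N-(2,6-dimethylcyclohexylidene)-1-phenylethanamine; 4 methyl vinyl ketone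
Product: 6 (2R)-2,6-dimethyl-2-(3-oxobutyl)cyclohexan-1-one (C6 epimer mixture), via Michael adduct imine 5 (not isolated)
Conditions: THF, rt → 40 °C; then 20% aq. AcOH, rt
Reagents that add atoms: water, O
Why: Chiral-imine Michael addition (deracemising alkylation): the secondary enamine tautomer adds to the enone in an aza-ene-like transition state on the face anti to the phenyl group of the auxiliary, which for the (S)-amine should set the quaternary centre as R in the sense established for 2-methylcyclohexanone; C6 is not controlled here and need not be.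

Step 3
Reactants: 6 (2R)-2,6-dimethyl-2-(3-oxobutyl)cyclohexan-1-one
Product: 7 (4aR,8R)-4a,8-dimethyl-4,4a,5,6,7,8-hexahydronaphthalen-2(3H)-one
Conditions: NaOMe, MeOH, 65 °C
Reagents that add atoms: none
Why: Intramolecular aldol condensation (ring closure of a Robinson annulation); under the equilibrating alkoxide conditions the γ-centre C8 epimerises through the dienolate to the equatorial methyl, trans to the axial angular methyl (the cis isomer would carry a syn-diaxial Me/Me interaction), so both C6 epimers of 6 should converge and the secondary methyl centre is set here by thermodynamic control.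

Step 4
Reactants: 7 (4aR,8R)-4a,8-dimethyl-4,4a,5,6,7,8-hexahydronaphthalen-2(3H)-one
Product: 8 (4aR,8R)-1,8a-epoxy-4a,8-dimethyloctahydronaphthalen-2(1H)-one (epoxide diastereomers)
Conditions: 30% aq. H2O2, NaOH (cat.), MeOH, 0 °C → rt
Reagents that add atoms: hydrogen peroxide, OO
Why: Weitz–Scheffer nucleophilic epoxidation of the enone; the epoxide configuration is irrelevant because both diastereomers fragment to the same alkynone, and C8 is no longer epimerisable once the enone is consumed.

Step 5
Reactants: 8 (4aR,8R)-1,8a-epoxy-4a,8-dimethyloctahydronaphthalen-2(1H)-one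
Product: 10 (2R,6R)-2-(but-3-yn-1-yl)-2,6-dimethylcyclohexan-1-one, via epoxy tosylhydrazone 9 (not isolated)
Conditions: TsNHNH2 (1.1 equiv), AcOH/CH2Cl2 (1:1), −20 °C → rt
Reagents that add atoms: none
Why: Eschenmoser–Tanabe fragmentation: the tosylhydrazone opens the epoxide to an azoalkene alkoxide that fragments with loss of N2 and sulfinate into ring ketone and terminal alkyne; the cold, weakly acidic medium should not enolise the hindered ketone, so the trans relationship of the two methyl groups is carried over.

Step 6
Reactants: 10 (2R,6R)-2-(but-3-yn-1-yl)-2,6-dimethylcyclohexan-1-one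
Product: 11 (2R,6R)-2,6-dimethyl-2-(3-oxobutyl)cyclohexan-1-one
Conditions: (IPr)AuCl (2 mol%), AgSbF6 (2 mol%), 1,4-dioxane/H2O (2:1), 60 °C
Reagents that add atoms: water, O
Why: Gold(I)-catalysed Markovnikov hydration of the terminal alkyne under neutral conditions, which should spare the C6 centre and not re-close the aldol; it is placed before the methylenation because the later 1,6-enyne would cyclise under π-acid catalysis.

Step 7
Reactants: 11 (2R,6R)-2,6-dimethyl-2-(3-oxobutyl)cyclohexan-1-one
Product: 13 (2R,6R)-2-[(3S)-3-hydroxy-3-methylhex-5-en-1-yl]-2,6-dimethylcyclohexan-1-one, via borate ester 12 (not isolated)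
Conditions: allyl-B(OiPr)2 (1.5 equiv), 3,3′-Br2-BINOL (15 mol%) as the single enantiomer that leads to the 3S carbinol, PhCF3/PhMe (3:1), −35 °C; aq. NaHCO3 work-up
Reagents that add atoms: allyldiisopropoxyborane, C=CCB(OC(C)C)OC(C)C
Why: Chiral-diol-catalysed asymmetric allylboration of a ketone through a closed chair transition state with methyl axial; allyl is delivered to the Re face of the methyl ketone under catalyst control to set the tertiary carbinol (3S), and the ring ketone, flanked by a quaternary and a tertiary carbon, is too hindered to react.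

Step 8
Reactants: 13 (2R,6R)-2-[(3S)-3-hydroxy-3-methylhex-5-en-1-yl]-2,6-dimethylcyclohexan-1-one
Product: 14 (4S)-6-[(1R,3R)-1,3-dimethyl-2-methylidenecyclohexyl]-4-methylhex-1-en-4-ol
Conditions: Zn, CH2Br2, TiCl4, THF, 0 °C (reagent pre-formed); then 13, CH2Cl2, rt
Reagents that add atoms: dibromomethane, BrCBr
Why: Takai–Lombardo methylenation with the non-basic gem-dimetallic Zn/Ti methylene reagent, which converts hindered α-epimerisable ketones to methylene compounds without epimerisation; the free tertiary alcohol only consumes reagent and the terminal alkene is inert.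

Step 9
Reactants: 14 (4S)-6-[(1R,3R)-1,3-dimethyl-2-methylidenecyclohexyl]-4-methylhex-1-en-4-ol
Product: 16 (6R)-6-{2-[(1R,3R)-1,3-dimethyl-2-methylidenecyclohexyl]ethyl}-6-methyloxan-2-ol (anomers), via hydroxy aldehyde 15 (not isolated)
Conditions: Rh(acac)(CO)2 (1 mol%), Xantphos (2 mol%), CO/H2 (1:1, 10 bar), toluene, 70 °C
Reagents that add atoms: carbon monoxide, [C-]#[O+]
Why: Linear-selective Rh-catalysed hydroformylation of the monosubstituted alkene (the exocyclic 1,1-disubstituted alkene next to a quaternary carbon is too hindered to react), after which the δ-hydroxy aldehyde closes spontaneously to the six-membered lactol.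

Step 10
Reactants: 16 (6R)-6-{2-[(1R,3R)-1,3-dimethyl-2-methylidenecyclohexyl]ethyl}-6-methyloxan-2-ol
Product: 18 (2R)-2-{2-[(1R,3R)-1,3-dimethyl-2-methylidenecyclohexyl]ethyl}-2-methyl-3,4-dihydro-2H-pyran, via anomeric mesylate 17 (not isolated)
Conditions: MsCl (1.5 equiv), Et3N (5 equiv), CH2Cl2, 0 °C → reflux
Reagents that add atoms: none
Why: Lactol dehydration by anomeric sulfonylation and amine-mediated elimination, the standard glycal-type preparation of 3,4-dihydro-2H-pyrans; the quaternary C2 cannot epimerise.

Step 11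
Reactants: 18 (2R)-2-{2-[(1R,3R)-1,3-dimethyl-2-methylidenecyclohexyl]ethyl}-2-methyl-3,4-dihydro-2H-pyran; 19 dimethyl squarate
Product: 22 4-[(2R)-2-{2-[(1R,3R)-1,3-dimethyl-2-methylidenecyclohexyl]ethyl}-2-methyl-3,4-dihydro-2H-pyran-6-yl]-2,3,4-trimethoxycyclobut-2-en-1-one (both C4 epimers), via 6-lithiodihydropyran 20 (not isolated), via lithium alkoxide 21 (not isolated)
Conditions: t-BuLi (1.1 equiv), THF, −78 → 0 °C; cannulation into 19, THF, −78 °C; MeOTf (1.5 equiv), −78 → 0 °C; Et3N-deactivated silica
Reagents that add atoms: methyl trifluoromethanesulfonate, COS(=O)(=O)C(F)(F)F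
Why: Lithiation of the α-alkoxyvinyl C–H of the dihydropyran, 1,2-addition of the vinyllithium to one carbonyl of the squarate ester and O-methylation of the lithium alkoxide, the standard entry to 4-alkenyl-4-alkoxycyclobutenones; the new cyclobutenone centre forms without control, which is immaterial because it becomes sp2 in step 12.

Step 12
Reactants: 22 4-[(2R)-2-{2-[(1R,3R)-1,3-dimethyl-2-methylidenecyclohexyl]ethyl}-2-methyl-3,4-dihydro-2H-pyran-6-yl]-2,3,4-trimethoxycyclobut-2-en-1-one
Product: 25 (2S)-2-{2-[(1R,3R)-1,3-dimethyl-2-methylidenecyclohexyl]ethyl}-6,7,8-trimethoxy-2-methyl-3,4-dihydro-2H-chromen-5-ol, via dienylketene 23 (not isolated), via cyclohexadienone 24 (not isolated)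
Conditions: p-xylene (degassed, 0.02 M), 140 °C, Ar
Reagents that add atoms: none
Why: Heating opens the cyclobutenone by conrotatory 4π-electrocyclic cleavage of the C1–C4 bond to dienylketene 23, and the ketene carbon then bonds to C5 of the dihydropyran (the enol-ether β-carbon) in a thermal disrotatory 6π-electrocyclisation that closes the six-membered carbocycle as dienone 24; enolisation gives the benzene ring of 25 with the ketene oxygen as the free C5 hydroxyl and the methoxy groups at C6, C7 and C8. The closest known reaction type is the thermal ring expansion of 4-alkenyl-4-alkoxycyclobutenones to alkoxyphenols (Moore rearrangement), which is established for cyclic enol-ether substituents. The selectivity needed is torquoselective opening with the dihydropyranyl group turning inward toward the ketene; the C4 methoxy donor secures this by its strong preference for outward rotation, so both C4 epimers of 22 should give the same (Z)-dienylketene. The placement of the five oxygens is fixed by connectivity, because only the β-carbon of the enol ether can reach the ketene carbon. No stereocentre is created (the sp3 carbon of 24 is lost on aromatisation), and the C2 quaternary centre, the ring centres and the hindered exocyclic alkene take no part at 140 °C. The electron-rich phenol is air-sensitive, hence degassed solvent and argon.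

Step 13
Reactants: 25 (2S)-2-{2-[(1R,3R)-1,3-dimethyl-2-methylidenecyclohexyl]ethyl}-6,7,8-trimethoxy-2-methyl-3,4-dihydro-2H-chromen-5-ol
Product: 27 (2S)-2-{2-[(1R,3R)-1,3-dimethyl-2-methylidenecyclohexyl]ethyl}-6,7,8-trimethoxy-2-methyl-2H-chromen-5-ol, via ortho-quinone methide 26 (not isolated)
Conditions: DDQ (1.05 equiv), dry benzene, rt → 60 °C, Ar
Reagents that add atoms: none
Why: DDQ dehydrogenation of a hydroxychroman: hydride abstraction from benzylic C4 ortho to the free C5 phenol gives the ortho-quinone methide, which tautomerises by 1,5-hydrogen shift from C3 to the 2H-chromene; the quaternary C2 and the unactivated exocyclic alkene should not be touched.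

**Compound list**

1 | 2,6-dimethylcyclohexan-1-one (cis/trans mixture) | CC1CCCC(C)C1=O | starting material
2 | (S)-1-phenylethylamine | C[C@H](N)c1ccccc1 | starting material
3 | (1S)-N-(2,6-dimethylcyclohexylidene)-1-phenylethanamine (ring epimers) | CC1CCCC(C)C1=N[C@@H](C)c1ccccc1 | intermediate
4 | methyl vinyl ketone (but-3-en-2-one) | C=CC(C)=O | starting material
5 | (1S)-N-[(2R)-2,6-dimethyl-2-(3-oxobutyl)cyclohexylidene]-1-phenylethanamine (not isolated) | CC1CCC[C@](C)(CCC(C)=O)C1=N[C@@H](C)c1ccccc1 | intermediate
6 | (2R)-2,6-dimethyl-2-(3-oxobutyl)cyclohexan-1-one (C6 epimer mixture) | CC1CCC[C@](C)(CCC(C)=O)C1=O | intermediate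
7 | (4aR,8R)-4a,8-dimethyl-4,4a,5,6,7,8-hexahydronaphthalen-2(3H)-one | O=C1C=C2[C@H](C)CCC[C@]2(C)CC1 | intermediate
8 | (4aR,8R)-1,8a-epoxy-4a,8-dimethyloctahydronaphthalen-2(1H)-one (epoxide diastereomers) | O=C1C2OC23[C@H](C)CCC[C@]3(C)CC1 | intermediate
9 | p-toluenesulfonylhydrazone of 8 (not isolated) | Cc1ccc(cc1)S(=O)(=O)NN=C1C2OC23[C@H](C)CCC[C@]3(C)CC1 | intermediate
10 | (2R,6R)-2-(but-3-yn-1-yl)-2,6-dimethylcyclohexan-1-one | O=C1[C@H](C)CCC[C@]1(C)CCC#C | intermediate
11 | (2R,6R)-2,6-dimethyl-2-(3-oxobutyl)cyclohexan-1-one | O=C1[C@H](C)CCC[C@]1(C)CCC(C)=O | intermediate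
12 | diisopropyl (3S)-1-[(1R,3R)-1,3-dimethyl-2-oxocyclohexyl]-3-methylhex-5-en-3-yl borate (not isolated) | O=C1[C@H](C)CCC[C@]1(C)CC[C@](C)(OB(OC(C)C)OC(C)C)CC=C | intermediate
13 | (2R,6R)-2-[(3S)-3-hydroxy-3-methylhex-5-en-1-yl]-2,6-dimethylcyclohexan-1-one | O=C1[C@H](C)CCC[C@]1(C)CC[C@](C)(O)CC=C | intermediate
14 | (4S)-6-[(1R,3R)-1,3-dimethyl-2-methylidenecyclohexyl]-4-methylhex-1-en-4-ol | C=C1[C@H](C)CCC[C@]1(C)CC[C@](C)(O)CC=C | intermediate
15 | (5R)-7-[(1R,3R)-1,3-dimethyl-2-methylidenecyclohexyl]-5-hydroxy-5-methylheptanal (not isolated) | C=C1[C@H](C)CCC[C@]1(C)CC[C@](C)(O)CCCC=O | intermediate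
16 | (6R)-6-{2-[(1R,3R)-1,3-dimethyl-2-methylidenecyclohexyl]ethyl}-6-methyloxan-2-ol (anomers) | C=C1[C@H](C)CCC[C@]1(C)CC[C@@]1(C)CCCC(O)O1 | intermediate
17 | anomeric methanesulfonate of 16 (not isolated) | C=C1[C@H](C)CCC[C@]1(C)CC[C@@]1(C)CCCC(OS(C)(=O)=O)O1 | intermediate
18 | (2R)-2-{2-[(1R,3R)-1,3-dimethyl-2-methylidenecyclohexyl]ethyl}-2-methyl-3,4-dihydro-2H-pyran | C=C1[C@H](C)CCC[C@]1(C)CC[C@@]1(C)CCC=CO1 | intermediate
19 | dimethyl squarate (3,4-dimethoxycyclobut-3-ene-1,2-dione) | COC1=C(OC)C(=O)C1=O | starting material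
20 | 6-lithio derivative of 18 (not isolated) | C=C1[C@H](C)CCC[C@]1(C)CC[C@@]1(C)CCC=C([Li])O1 | intermediate
21 | lithium 1-(dihydropyran-6-yl)-2,3-dimethoxy-4-oxocyclobut-2-en-1-olate from 20 and 19 (not isolated) | C=C1[C@H](C)CCC[C@]1(C)CC[C@@]1(C)CCC=C(O1)C1([O-])C(OC)=C(OC)C1=O.[Li+] | intermediate
22 | 4-[(2R)-2-{2-[(1R,3R)-1,3-dimethyl-2-methylidenecyclohexyl]ethyl}-2-methyl-3,4-dihydro-2H-pyran-6-yl]-2,3,4-trimethoxycyclobut-2-en-1-one (both C4 epimers) | C=C1[C@H](C)CCC[C@]1(C)CC[C@@]1(C)CCC=C(O1)C1(OC)C(OC)=C(OC)C1=O | intermediate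
23 | (Z)-4-(dihydropyran-6-yl)-2,3,4-trimethoxybuta-1,3-dien-1-one, the dienylketene from 22 (not isolated) | C=C1[C@H](C)CCC[C@]1(C)CC[C@@]1(C)CCC=C(O1)/C(OC)=C(OC)\C(OC)=C=O | intermediate
24 | 6,7,8-trimethoxy-2,3,4,4a-tetrahydro-5H-chromen-5-one bearing the C2 substituents, the dienone from 23 (not isolated) | C=C1[C@H](C)CCC[C@]1(C)CC[C@@]1(C)CCC2C(=O)C(OC)=C(OC)C(OC)=C2O1 | intermediate
25 | (2S)-2-{2-[(1R,3R)-1,3-dimethyl-2-methylidenecyclohexyl]ethyl}-6,7,8-trimethoxy-2-methyl-3,4-dihydro-2H-chromen-5-ol | C=C1[C@H](C)CCC[C@]1(C)CC[C@@]1(C)CCc2c(O)c(OC)c(OC)c(OC)c2O1 | intermediate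
26 | ortho-quinone methide of 25 (C4=C4a, C5=O; not isolated) | C=C1[C@H](C)CCC[C@]1(C)CC[C@@]1(C)CC=C2C(=O)C(OC)=C(OC)C(OC)=C2O1 | intermediate
27 | (2S)-2-{2-[(1R,3R)-1,3-dimethyl-2-methylidenecyclohexyl]ethyl}-6,7,8-trimethoxy-2-methyl-2H-chromen-5-ol | C=C1[C@H](C)CCC[C@]1(C)CC[C@@]1(C)C=Cc2c(O)c(OC)c(OC)c(OC)c2O1 | target

**Totals**

Total step count: 13. Longest linear sequence: 13 steps (1 → 27); dimethyl squarate enters at step 11.

**Steps most likely to fail**

1. Step 7. The catalyst may discriminate poorly between methyl and the unbranched CH2CH2 chain, giving an epimer mixture at a carbinol carbon remote from the ring centres that would be hard to separate. The fallback sets the centre by epoxidation instead of carbonyl addition; it sets out from 10 and returns at 14, bypassing steps 6–8. Alkynone 10 is methylenated under the Takai–Lombardo conditions of step 8 to the enyne F1. Zr-catalysed methylalumination of the terminal alkyne (Me3Al, Cp2ZrCl2, CH2Cl2; the hindered exocyclic alkene is inert) and trapping of the alkenylalanate with paraformaldehyde should give the (E)-allylic alcohol F2. Sharpless asymmetric epoxidation with L-(+)-diethyl tartrate, Ti(OiPr)4 and t-BuOOH then fixes the tertiary C–O centre, by the allylic-alcohol face rule, in the (2S,3S)-epoxy alcohol F3. Dess–Martin oxidation gives the epoxy aldehyde F4 and Wittig methylenation (Ph3P=CH2, THF, −78 → 0 °C) the vinyl epoxide F5. Pd(0)/n-Bu3P-catalysed hydrogenolysis with HCO2H–Et3N cleaves only the allylic C–O bond and delivers hydride to the internal allylic carbon, giving homoallylic alcohol 14 with the tertiary centre retained.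

2. Step 13. The oxidant may attack the electron-rich para-methoxyphenol itself (quinone formation with loss of a methyl group, or further oxidation of the chromene) in competition with benzylic hydride abstraction. The fallback sets out from 25 and returns at 27. Acetylation (Ac2O, pyridine, DMAP) gives the chroman acetate F7, in which phenol oxidation is blocked. DDQ in refluxing dioxane should then dehydrogenate through the C4 benzylic cation stabilised by O1 and the para 7-methoxy group, as in non-phenolic alkoxychromans, to the chromene acetate F8. K2CO3 in MeOH removes the acetate to give 27.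

3. Step 8. Methylenation of a ketone flanked by a quaternary and a tertiary carbon may be incomplete, and prolonged exposure to the Lewis-acidic reagent may ionise the tertiary homoallylic alcohol or erode the C6 centre. The fallback is an addition–elimination sequence; it sets out from 13 and returns at 14. Addition of Me3SiCH2Li/CeCl3 (3 equiv, THF, −78 °C; the organocerium reagent adds to hindered enolisable ketones without enolisation) gives the β-hydroxysilane F6. KH in THF then effects Peterson syn-elimination to 14.

**Further compounds**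

F1 | step 7 | (1R,3R)-1-(but-3-yn-1-yl)-1,3-dimethyl-2-methylidenecyclohexane | C=C1[C@H](C)CCC[C@]1(C)CCC#C
F2 | step 7 | (2E)-5-[(1R,3R)-1,3-dimethyl-2-methylidenecyclohexyl]-3-methylpent-2-en-1-ol | C=C1[C@H](C)CCC[C@]1(C)CC/C(C)=C/CO
F3 | step 7 | [(2S,3S)-3-{2-[(1R,3R)-1,3-dimethyl-2-methylidenecyclohexyl]ethyl}-3-methyloxiran-2-yl]methanol | C=C1[C@H](C)CCC[C@]1(C)CC[C@]1(C)O[C@H]1CO
F4 | step 7 | (2R,3S)-3-{2-[(1R,3R)-1,3-dimethyl-2-methylidenecyclohexyl]ethyl}-3-methyloxirane-2-carbaldehyde | C=C1[C@H](C)CCC[C@]1(C)CC[C@]1(C)O[C@H]1C=O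
F5 | step 7 | (2S,3S)-2-ethenyl-3-{2-[(1R,3R)-1,3-dimethyl-2-methylidenecyclohexyl]ethyl}-3-methyloxirane | C=C1[C@H](C)CCC[C@]1(C)CC[C@]1(C)O[C@H]1C=C
F6 | step 8 | (2R,6R)-2-[(3S)-3-hydroxy-3-methylhex-5-en-1-yl]-2,6-dimethyl-1-[(trimethylsilyl)methyl]cyclohexan-1-ol (C1 epimers) | C[Si](C)(C)CC1(O)[C@H](C)CCC[C@]1(C)CC[C@](C)(O)CC=C
F7 | step 13 | (2S)-2-{2-[(1R,3R)-1,3-dimethyl-2-methylidenecyclohexyl]ethyl}-6,7,8-trimethoxy-2-methyl-3,4-dihydro-2H-chromen-5-yl acetate | C=C1[C@H](C)CCC[C@]1(C)CC[C@@]1(C)CCc2c(OC(C)=O)c(OC)c(OC)c(OC)c2O1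
F8 | step 13 | (2S)-2-{2-[(1R,3R)-1,3-dimethyl-2-methylidenecyclohexyl]ethyl}-6,7,8-trimethoxy-2-methyl-2H-chromen-5-yl acetate | C=C1[C@H](C)CCC[C@]1(C)CC[C@@]1(C)C=Cc2c(OC(C)=O)c(OC)c(OC)c(OC)c2O1
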